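**Assumption:** the SMILES is taken as the 8‑O‑tigloyl furanoheliangolide, with germacrane numbering C1–C15: 6,12‑olide, 3,10‑epoxy‑1‑one, 4Z‑ene, 11(13)‑ene. The configuration is (6R,7R,8R,10R).

## Retrosynthetic overview
1. The C8 tiglate comes from the C8 alcohol. The trans‑fused α‑methylene‑γ‑lactone and the 10‑membered ring are closed together by an intramolecular Cr(II) (Hiyama/NHK) allylation: a Z‑enal (C6) plus a 2‑(bromomethyl)alkenoate (C7) gives the C6–C7 bond, then lactonization.
2. The furan‑3(2H)‑one bridge is made before macrocyclization, by 5‑endo‑dig oxa‑Michael cycloisomerization of a tertiary α‑hydroxy ynone. The ynone comes from a lithium Z‑enynide added to a quaternary α‑hydroxy aldehyde.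
3. C10 is set by Sharpless epoxidation of methallyl alcohol. The epoxide is opened by a dithiane acyl‑anion equivalent, and C8 is set by ketoreductase reduction of the resulting α‑silyloxy ketone.
4. The C7 acrylate comes from a Morita–Baylis–Hillman reaction on the C7 aldehyde, followed by SN2′ bromination.
5. Ring order: furanone (5), then the 10‑membered carbocycle together with the lactone precursor (NHK), then the γ‑lactone.

## Route

**Step 1**
Reactants: 1, 2‑methylprop‑2‑en‑1‑ol (methallyl alcohol)
Product: 2, (S)‑(2‑methyloxiran‑2‑yl)methanol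
Conditions: Ti(OiPr)4 (10 mol%), L‑(+)‑DET (12 mol%), TBHP, 3 Å MS, CH2Cl2, –20 °C; cold tartrate work‑up; product kept as a solution (volatile)
Reagents that add atoms: tert‑butyl hydroperoxide, CC(C)(C)OO (supplies the epoxide O)
Why: Sharpless asymmetric epoxidation sets the future C10 quaternary centre (~90% ee); the minor enantiomer is carried as a diastereomer and removed by chromatography after Step 8.

**Step 2**
Reactants: 2
Product: 3, (R)‑2‑[(benzyloxy)methyl]‑2‑methyloxirane
Conditions: NaH, BnBr, TBAI (cat.), THF, 0 °C → rt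
Reagents that add atoms: benzyl bromide, BrCc1ccccc1
Why: Williamson etherification gives an organolithium‑compatible ether, and the quaternary centre is untouched (the label changes from S to R only because the CIP priorities change).

**Step 3**
Reactants: 3; 4, 1,3‑dithiane
Product: 5, (R)‑1‑(benzyloxy)‑3‑(1,3‑dithian‑2‑yl)‑2‑methylpropan‑2‑ol
Conditions: 4, n‑BuLi, THF, –30 °C; then 3, –78 → 0 °C
Reagents that add atoms: none
Why: Corey–Seebach SN2 opening at the unhindered epoxide CH2 (C9) leaves C10 intact and installs C8 as an acyl‑anion equivalent.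

**Step 4**
Reactants: 5
Product: 6, (R)‑1‑(benzyloxy)‑3‑[2‑(hydroxymethyl)‑1,3‑dithian‑2‑yl]‑2‑methylpropan‑2‑ol
Conditions: n‑BuLi (2.3 equiv), THF, –78 → –20 °C; then HCHO(g), –78 → 0 °C
Reagents that add atoms: formaldehyde, C=O
Why: the alkoxide/dithianyl dianion is hydroxymethylated, which supplies C7.

**Step 5**
Reactants: 6
Product: 7, the primary TBS ether of 6
Conditions: TBSCl, imidazole, DMF, rt
Reagents that add atoms: TBSCl, CC(C)(C)[Si](C)(C)Cl
Why: the primary alcohol silylates selectively and the tertiary C10–OH does not react.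

**Step 6**
Reactants: 7
Product: 8, (R)‑5‑(benzyloxy)‑1‑(TBSO)‑4‑hydroxy‑4‑methylpentan‑2‑one
Conditions: PhI(OCOCF3)2, NaHCO3, MeCN/H2O 9:1, 0 °C
Reagents that add atoms: water, O (supplies the ketone O)
Why: oxidative dethioacetalization under buffered conditions unmasks the C8 ketone without touching the silyl or benzyl ethers.

**Step 7**
Reactants: 8
Product: 9, (2R,4R)‑5‑(benzyloxy)‑1‑(TBSO)‑4‑methylpentane‑2,4‑diol
Conditions: ketoreductase (NADPH‑dependent oxidoreductase, selected from a panel for the (R)‑alcohol), NADP+ (cat.), iPrOH (10% v/v, cofactor recycling), KPi pH 7.0/DMSO 9:1, 30 °C, 24 h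
Reagents that add atoms: none
Why: enzymatic asymmetric ketone reduction delivers hydride to one face of the ketone and sets C8 (R) independently of the remote C10 centre.

**Step 8**
Reactants: 9
Product: 10, (2R,4R)‑1‑(benzyloxy)‑4,5‑bis(TBSO)‑2‑methylpentan‑2‑ol
Conditions: TBSCl, imidazole, DMAP (cat.), DMF, 40 °C
Reagents that add atoms: TBSCl, CC(C)(C)[Si](C)(C)Cl
Why: the secondary C8–OH is protected chemoselectively over the tertiary OH, which prevents later β‑elimination from the allylchromium; any C10‑epimer is removed by chromatography here.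

**Step 9**
Reactants: 10
Product: 11, (2R,4R)‑4,5‑bis(TBSO)‑2‑methylpentane‑1,2‑diol
Conditions: H2 (1 atm), Pd(OH)2/C, EtOAc, rt
Reagents that add atoms: none
Why: hydrogenolytic debenzylation is safe because the sulfur has already been removed and no unsaturation is present yet.

**Step 10**
Reactants: 11
Product: 12, (2R,4R)‑4,5‑bis(TBSO)‑2‑hydroxy‑2‑methylpentanal
Conditions: (COCl)2, DMSO, Et3N, CH2Cl2, –78 → 0 °C
Reagents that add atoms: none
Why: Swern oxidation is selective for the primary alcohol and avoids vicinal‑diol cleavage; the aldehyde has no α‑H, so nothing can epimerize.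

**Step 11**
Reactants: 13, 2‑butyn‑1‑ol
Product: 14, (Z)‑3‑iodobut‑2‑en‑1‑ol
Conditions: Red‑Al, THF, 0 °C → rt; EtOAc, –78 °C; I2, –78 °C → rt
Reagents that add atoms: iodine, II
Why: trans‑hydroalumination through a five‑membered alkoxyaluminate places I cis to CH2OH, which is the Z geometry needed for the ring alkene.

**Step 12**
Reactants: 14
Product: 15, (Z)‑1‑[(3‑iodobut‑2‑enyloxy)methyl]‑4‑methoxybenzene (the PMB ether)
Conditions: NaH, PMBCl, TBAI (cat.), THF/DMF, 0 °C → rt
Reagents that add atoms: 4‑methoxybenzyl chloride, COc1ccc(CCl)cc1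
Why: the PMB ether survives the lithiation, MnO2, base and acid steps ahead and is removed orthogonally by DDQ.

**Step 13**
Reactants: 15; 16, trimethylsilylacetylene
Product: 17, the (Z)‑TMS‑enyne
Conditions: Pd(PPh3)2Cl2 (3 mol%), CuI (6 mol%), Et3N, THF, rt
Reagents that add atoms: none
Why: Sonogashira coupling proceeds with retention of alkene geometry, so the alkyne ends up cis to CH2OPMB.

**Step 14**
Reactants: 17
Product: 18, the terminal (Z)‑enyne
Conditions: K2CO3, MeOH, rt
Reagents that add atoms: none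
Why: protodesilylation under mild base leaves the PMB ether and the alkene geometry intact.

**Step 15**
Reactants: 12; 18
Product: 19, the propargylic diol (C1 epimeric mixture; C8 and C10 as in 12)
Conditions: 18 (3 equiv), n‑BuLi (3 equiv), THF, –78 °C; add 12; –78 → –20 °C
Reagents that add atoms: none
Why: acetylide addition to the non‑enolizable aldehyde forms C1–C2; the C1 centre is destroyed in the next step.

**Step 16**
Reactants: 19
Product: 20, the α‑hydroxy ynone
Conditions: MnO2 (20 equiv), CH2Cl2, rt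
Reagents that add atoms: none
Why: MnO2 oxidizes only the propargylic secondary alcohol, and the tertiary alcohol is untouched.

**Step 17**
Reactants: 20
Product: 21, the furan‑3(2H)‑one (C10 bridged to C3 through O, with C6–OPMB, C7–OTBS and C8–OTBS)
Conditions: DBU (20 mol%), CH2Cl2, 0 °C → rt
Reagents that add atoms: none
Why: base‑catalysed 5‑endo‑dig oxa‑Michael cycloisomerization forms the C3–O bond only, so the C10 configuration is retained.

**Step 18**
Reactants: 21
Product: 22, the primary alcohol (C7–OH) with C8–OTBS retained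
Conditions: CSA (10 mol%), MeOH/CH2Cl2 1:1, 0 °C
Reagents that add atoms: none
Why: a primary TBS ether is cleaved selectively over the vicinal secondary TBS ether, and PMB and the furanone survive.

**Step 19**
Reactants: 22
Product: 23, the α‑silyloxy aldehyde (C7 aldehyde)
Conditions: Dess–Martin periodinane, NaHCO3, CH2Cl2, 0 °C → rt
Reagents that add atoms: none
Why: buffered periodinane oxidation avoids epimerization of C8, and the aldehyde is used immediately.

**Step 20**
Reactants: 23; 24, methyl acrylate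
Product: 25, the Baylis–Hillman adduct (C7 epimeric mixture)
Conditions: DABCO (1 equiv), methyl acrylate (15 equiv), MeOH, rt, 4 d
Reagents that add atoms: none
Why: the Morita–Baylis–Hillman reaction builds the C11 acrylate, and the new C7 carbinol stereocentre is erased in the next step.

**Step 21**
Reactants: 25
Product: 26, the allylic bromide: C8–CH=C(CO2Me)–CH2Br (alkene geometry not specified)
Conditions: MsCl, Et3N, CH2Cl2, 0 °C; then LiBr, THF, rt
Reagents that add atoms: lithium bromide, [Li+].[Br-]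
Why: SN2′ ionization of the mesylate/chloride followed by bromide capture gives the 2‑(bromomethyl)alkenoate, and the allylchromium formed later equilibrates, so the alkene geometry does not matter.

**Step 22**
Reactants: 26
Product: 27, the Z‑allylic primary alcohol (C6–OH)
Conditions: DDQ, CH2Cl2/pH 7 phosphate buffer 18:1, 0 °C
Reagents that add atoms: none
Why: oxidative PMB removal is orthogonal to the silyl ether, the allyl bromide and the acrylate.

**Step 23**
Reactants: 27
Product: 28, the Z‑enal (C6 aldehyde, cis to the furanone C3)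
Conditions: Dess–Martin periodinane, NaHCO3, CH2Cl2, 0 °C
Reagents that add atoms: none
Why: mild buffered oxidation preserves the Z‑alkene, and the unstable enal is taken straight into the next step.

**Step 24**
Reactants: 28
Product: 29, the macrocyclic anti hydroxy ester (6R,7S by CIP, 8R,10R; trans C6/C7)
Conditions: CrCl2 (10 equiv), DMF (0.003 M), 25 °C, substrate added by syringe pump over 6 h
Reagents that add atoms: none
Why: intramolecular Hiyama/Nozaki–Hiyama–Kishi allylation goes through a chair transition state and sets the C6/C7 anti (trans) relationship, with the C8 centre and the rigid cis‑enal/furanone template directing the face; the diastereomers are separable.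

**Step 25**
Reactants: 29
Product: 30, the C8‑TBS lactone (6R,7S,8R,10R; the 7S label comes only from Si in the CIP ranking)
Conditions: PPTS (0.5 equiv), PhMe, 60 °C
Reagents that add atoms: none
Why: acid‑catalysed γ‑lactonization of the C6–OH onto the C12 methyl ester closes the trans‑fused α‑methylene‑γ‑butyrolactone, with no change at the stereocentres.

**Step 26**
Reactants: 30
Product: 31, the C8 alcohol (6R,7R,8R,10R)
Conditions: HF·pyridine, pyridine/THF, 0 °C → rt
Reagents that add atoms: none
Why: buffered fluoride removes the TBS group under non‑basic conditions, so translactonization is avoided.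

**Step 27**
Reactants: 31; 32, tiglic acid ((E)‑2‑methylbut‑2‑enoic acid)
Product: 33, Atripliciolide tiglate (target)
Conditions: 32, 2,4,6‑Cl3C6H2COCl, Et3N, THF, rt; then 31, DMAP, PhMe, rt
Reagents that add atoms: none
Why: Yamaguchi esterification through the mixed anhydride installs the tiglate and retains the E geometry.

## Compound list
1 | 2‑methylprop‑2‑en‑1‑ol | C=C(C)CO | starting material
2 | (S)‑(2‑methyloxiran‑2‑yl)methanol | C[C@]1(CO)CO1 | intermediate
3 | (R)‑2‑[(benzyloxy)methyl]‑2‑methyloxirane | C[C@]1(COCc2ccccc2)CO1 | intermediate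
4 | 1,3‑dithiane | C1CSCSC1 | starting material
5 | (R)‑1‑(benzyloxy)‑3‑(1,3‑dithian‑2‑yl)‑2‑methylpropan‑2‑ol | C[C@](O)(COCc1ccccc1)CC1SCCCS1 | intermediate
6 | (R)‑1‑(benzyloxy)‑3‑[2‑(hydroxymethyl)‑1,3‑dithian‑2‑yl]‑2‑methylpropan‑2‑ol | C[C@](O)(COCc1ccccc1)CC1(CO)SCCCS1 | intermediate
7 | TBS ether of 6 | C[C@](O)(COCc1ccccc1)CC1(CO[Si](C)(C)C(C)(C)C)SCCCS1 | intermediate
8 | (R)‑5‑(benzyloxy)‑1‑(TBSO)‑4‑hydroxy‑4‑methylpentan‑2‑one | C[C@](O)(COCc1ccccc1)CC(=O)CO[Si](C)(C)C(C)(C)C | intermediate
9 | (2R,4R)‑5‑(benzyloxy)‑1‑(TBSO)‑4‑methylpentane‑2,4‑diol | C[C@](O)(COCc1ccccc1)C[C@@H](O)CO[Si](C)(C)C(C)(C)C | intermediate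
10 | (2R,4R)‑1‑(benzyloxy)‑4,5‑bis(TBSO)‑2‑methylpentan‑2‑ol | C[C@](O)(COCc1ccccc1)C[C@@H](O[Si](C)(C)C(C)(C)C)CO[Si](C)(C)C(C)(C)C | intermediate
11 | (2R,4R)‑4,5‑bis(TBSO)‑2‑methylpentane‑1,2‑diol | C[C@](O)(CO)C[C@@H](O[Si](C)(C)C(C)(C)C)CO[Si](C)(C)C(C)(C)C | intermediate
12 | (2R,4R)‑4,5‑bis(TBSO)‑2‑hydroxy‑2‑methylpentanal | C[C@](O)(C=O)C[C@@H](O[Si](C)(C)C(C)(C)C)CO[Si](C)(C)C(C)(C)C | intermediate
13 | 2‑butyn‑1‑ol | CC#CCO | starting material
14 | (Z)‑3‑iodobut‑2‑en‑1‑ol | C/C(I)=C/CO | intermediate
15 | PMB ether of 14 | C/C(I)=C/COCc1ccc(OC)cc1 | intermediate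
16 | trimethylsilylacetylene | C[Si](C)(C)C#C | starting material
17 | (Z)‑TMS‑enyne PMB ether | C[Si](C)(C)C#C/C(C)=C\COCc1ccc(OC)cc1 | intermediate
18 | (Z)‑terminal enyne PMB ether | C#C/C(C)=C\COCc1ccc(OC)cc1 | intermediate
19 | propargylic diol (C1 epimeric mixture) | C[C@](O)(C(O)C#C/C(C)=C\COCc1ccc(OC)cc1)C[C@@H](O[Si](C)(C)C(C)(C)C)CO[Si](C)(C)C(C)(C)C | intermediate
20 | α‑hydroxy ynone | C[C@](O)(C(=O)C#C/C(C)=C\COCc1ccc(OC)cc1)C[C@@H](O[Si](C)(C)C(C)(C)C)CO[Si](C)(C)C(C)(C)C | intermediate
21 | furan‑3(2H)‑one, bis‑TBS, PMB | C[C@]1(C[C@@H](O[Si](C)(C)C(C)(C)C)CO[Si](C)(C)C(C)(C)C)OC(/C(C)=C\COCc2ccc(OC)cc2)=CC1=O | intermediate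
22 | C7 primary alcohol | C[C@]1(C[C@@H](O[Si](C)(C)C(C)(C)C)CO)OC(/C(C)=C\COCc2ccc(OC)cc2)=CC1=O | intermediate
23 | C7 aldehyde | C[C@]1(C[C@@H](O[Si](C)(C)C(C)(C)C)C=O)OC(/C(C)=C\COCc2ccc(OC)cc2)=CC1=O | intermediate
24 | methyl acrylate | C=CC(=O)OC | starting material
25 | Baylis–Hillman adduct | C[C@]1(C[C@@H](O[Si](C)(C)C(C)(C)C)C(O)C(=C)C(=O)OC)OC(/C(C)=C\COCc2ccc(OC)cc2)=CC1=O | intermediate
26 | allylic bromide | C[C@]1(C[C@@H](O[Si](C)(C)C(C)(C)C)C=C(CBr)C(=O)OC)OC(/C(C)=C\COCc2ccc(OC)cc2)=CC1=O | intermediate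
27 | Z‑allylic alcohol | C[C@]1(C[C@@H](O[Si](C)(C)C(C)(C)C)C=C(CBr)C(=O)OC)OC(/C(C)=C\CO)=CC1=O | intermediate
28 | Z‑enal | C[C@]1(C[C@@H](O[Si](C)(C)C(C)(C)C)C=C(CBr)C(=O)OC)OC(/C(C)=C\C=O)=CC1=O | intermediate
29 | macrocyclic hydroxy methyl ester | C=C(C(=O)OC)[C@H]1[C@H](O)/C=C(/C)C2=CC(=O)[C@@](C)(C[C@H]1O[Si](C)(C)C(C)(C)C)O2 | intermediate
30 | C8‑TBS lactone | C=C1C(=O)O[C@@H]2/C=C(/C)C3=CC(=O)[C@@](C)(C[C@@H](O[Si](C)(C)C(C)(C)C)[C@@H]12)O3 | intermediate
31 | C8 alcohol | C=C1C(=O)O[C@@H]2/C=C(/C)C3=CC(=O)[C@@](C)(C[C@@H](O)[C@@H]12)O3 | intermediate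
32 | tiglic acid | OC(=O)/C(C)=C/C | starting material
33 | Atripliciolide tiglate | C=C1C(=O)O[C@@H]2/C=C(/C)C3=CC(=O)[C@@](C)(C[C@@H](OC(=O)/C(C)=C/C)[C@@H]12)O3 | target

**Total steps:** 27.
**Longest linear sequence:** 23 steps, from methallyl alcohol (Steps 1–10 and 15–27).

**Three steps most likely to fail**
1. **Step 24, macrocyclic NHK.** Risks are wrong C7/C8 diastereoselectivity, β‑elimination of the C8–OTBS from the allylchromium, and oligomerization. Fallback: change the disconnection. Prepare the isopropenyl analogue of 26 from 2‑methylbut‑1‑en‑3‑yne in place of 18. Do an intermolecular Cr‑allylation of acrolein, separate the trans lactone diastereomers, and close C4=C5 by ring‑closing metathesis with a Hoveyda–Grubbs II catalyst.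
2. **Step 20, MBH on the α‑silyloxy aldehyde.** Risks are slow conversion, C8 epimerization, and DABCO‑induced Z→E isomerization of the dienone. Fallback: build C7=C11 by Masamune–Roush HWE of aldehyde 23 with (MeO)2P(O)CH(CO2Me)CH2OTBS. Then remove the primary TBS group selectively and brominate the allylic alcohol (Appel).
3. **Step 7, ketoreductase reduction.** Risks are a poor enzyme hit, the wrong sense of reduction, or retro‑aldol of the β‑hydroxy ketone. Fallback: switch to chemical catalysis. Use Noyori–Ikariya asymmetric transfer hydrogenation of the α‑silyloxy ketone 8 with RuCl[(R,R)‑TsDPEN](p‑cymene) in HCO2H/Et3N.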